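**Retrosynthetic overview**

a) No ring is formed: rings A, C and B are bought intact as morin (1). The usual prenyl-acetophenone / chalcone / Algar–Flynn–Oyamada assembly is replaced by a late-stage C6–H prenylation of the flavonol.
b) Four O–CH2OMe disconnections: MOMCl (2) caps the unchelated 3-, 7-, 2'- and 4'-OH (3); the remaining chelated 5-OH then takes allyl bromide (4) to give 5.
c) Key disconnection C6–CH2: O5→C6 [3,3] shift of 5 through dienone 6 to the 6-allylphenol 7. C6 is the only open ortho position of O5, so C8 cannot compete.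
d) Disconnection of the prenyl C=C bond: cross-metathesis of 7 with 2-methyl-2-butene (8) gives 9.
e) Global MOM removal gives the target 10.

Assumption: the target has no stereocentre and no stereogenic double bond, so there is nothing to set as a single enantiomer; morin, sold as its hydrate, is dried before use.

**Route**

Step 1
Reactants: 1 morin [2-(2,4-dihydroxyphenyl)-3,5,7-trihydroxy-4H-chromen-4-one]; 2 chloromethyl methyl ether (MOMCl)
Product: 3 5-hydroxy-3,7-bis(methoxymethoxy)-2-[2,4-bis(methoxymethoxy)phenyl]-4H-chromen-4-one (3,7,2',4'-tetra-O-MOM-morin; only the 5-OH is free)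
Conditions: MOMCl (4.4 equiv), K2CO3 (6 equiv), acetone, 0 °C to 50 °C
Reagents that add atoms: chloromethyl methyl ether (compound 2), COCCl
Why: Williamson-type O-alkylation in which the four unchelated hydroxyls react, while the 5-OH, locked in a six-membered hydrogen bond to the C4 carbonyl, is the least acidic and least nucleophilic and stays free under mild carbonate conditions; no stereocentre is involved.

Step 2
Reactants: 3 3,7,2',4'-tetra-O-MOM-morin; 4 allyl bromide (3-bromoprop-1-ene)
Product: 5 5-(allyloxy)-3,7-bis(methoxymethoxy)-2-[2,4-bis(methoxymethoxy)phenyl]-4H-chromen-4-one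
Conditions: allyl bromide (3 equiv), K2CO3 (4 equiv), DMF, 60 °C
Reagents that add atoms: allyl bromide (compound 4), C=CCBr
Why: Williamson ether synthesis (SN2) in hot DMF breaks the chelate and O-allylates the only remaining hydroxyl, placing the migrating group on the one oxygen whose sole open ortho position is C6.

Step 3
Reactants: 5 5-(allyloxy)-3,7-bis(methoxymethoxy)-2-[2,4-bis(methoxymethoxy)phenyl]-4H-chromen-4-one
Product: 7 6-allyl-5-hydroxy-3,7-bis(methoxymethoxy)-2-[2,4-bis(methoxymethoxy)phenyl]-4H-chromen-4-one, via Claisen dienone 6 (not isolated)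
Conditions: Eu(fod)3 [Eu(C10H10F7O2)3] (10 mol %), PhCl, 130 °C, sealed tube
Reagents that add atoms: none
Why: Aromatic Claisen rearrangement ([3,3]-sigmatropic shift) accelerated by the oxophilic Lewis acid chelated between the C4 carbonyl and O5; C4a is blocked, so the allyl terminus can bond only to C6, and dienone 6 (transient C6 stereocentre, formed racemic and erased) enolizes to the re-chelated phenol 7 faster than any Cope shift to C8.

Step 4
Reactants: 7 6-allyl-5-hydroxy-3,7-bis(methoxymethoxy)-2-[2,4-bis(methoxymethoxy)phenyl]-4H-chromen-4-one; 8 2-methyl-2-butene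
Product: 9 5-hydroxy-3,7-bis(methoxymethoxy)-2-[2,4-bis(methoxymethoxy)phenyl]-6-(3-methylbut-2-en-1-yl)-4H-chromen-4-one
Conditions: 2-methyl-2-butene (excess, co-solvent), second-generation Grubbs catalyst RuCl2(=CHPh)(PCy3)(H2IMes) (5 mol %), CH2Cl2, 40 °C, sealed tube
Reagents that add atoms: 2-methyl-2-butene (compound 8), CC=C(C)C
Why: Olefin cross-metathesis exchanges the CH2 end of the terminal allyl olefin for the isopropylidene unit of the excess trisubstituted olefin, propene escapes and drives the equilibrium, and the chelated 5-OH, the aromatic rings and the tetrasubstituted C2=C3 enone bond are inert to the ruthenium carbene.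

Step 5
Reactants: 9 5-hydroxy-3,7-bis(methoxymethoxy)-2-[2,4-bis(methoxymethoxy)phenyl]-6-(3-methylbut-2-en-1-yl)-4H-chromen-4-one
Product: 10 2-(2,4-dihydroxyphenyl)-3,5,7-trihydroxy-6-(3-methylbut-2-en-1-yl)-4H-chromen-4-one (target, achiral)
Conditions: HCl (about 0.5 M in MeOH), MeOH, 40 °C, argon, stopped at full conversion
Reagents that add atoms: none
Why: Acid-catalysed acetal methanolysis (transacetalization) passes each methoxymethyl group to methanol, and dilute acid at mild temperature is too weak to protonate the trisubstituted prenyl olefin, so cyclization onto the 5-OH or 7-OH to a dimethylchroman is avoided.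

**Compound list**

1 | morin, 2-(2,4-dihydroxyphenyl)-3,5,7-trihydroxy-4H-chromen-4-one (achiral) | O=c1c(O)c(-c2ccc(O)cc2O)oc2cc(O)cc(O)c12 | starting material
2 | chloromethyl methyl ether (MOMCl) | COCCl | starting material
3 | 5-hydroxy-3,7-bis(methoxymethoxy)-2-[2,4-bis(methoxymethoxy)phenyl]-4H-chromen-4-one (achiral) | COCOc1cc(O)c2c(=O)c(OCOC)c(-c3ccc(OCOC)cc3OCOC)oc2c1 | intermediate
4 | allyl bromide (3-bromoprop-1-ene) | C=CCBr | starting material
5 | 5-(allyloxy)-3,7-bis(methoxymethoxy)-2-[2,4-bis(methoxymethoxy)phenyl]-4H-chromen-4-one (achiral) | C=CCOc1cc(OCOC)cc2oc(-c3ccc(OCOC)cc3OCOC)c(OCOC)c(=O)c12 | intermediate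
6 | Claisen dienone, 6-allyl-3,7-bis(methoxymethoxy)-2-[2,4-bis(methoxymethoxy)phenyl]-6H-chromene-4,5-dione (racemic at C6, transient, not isolated) | C=CCC1C(=O)C2=C(C=C1OCOC)OC(c1ccc(OCOC)cc1OCOC)=C(OCOC)C2=O | intermediate
7 | 6-allyl-5-hydroxy-3,7-bis(methoxymethoxy)-2-[2,4-bis(methoxymethoxy)phenyl]-4H-chromen-4-one (achiral) | C=CCc1c(OCOC)cc2oc(-c3ccc(OCOC)cc3OCOC)c(OCOC)c(=O)c2c1O | intermediate
8 | 2-methyl-2-butene | CC=C(C)C | starting material
9 | 5-hydroxy-3,7-bis(methoxymethoxy)-2-[2,4-bis(methoxymethoxy)phenyl]-6-(3-methylbut-2-en-1-yl)-4H-chromen-4-one (achiral) | CC(C)=CCc1c(OCOC)cc2oc(-c3ccc(OCOC)cc3OCOC)c(OCOC)c(=O)c2c1O | intermediate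
10 | 2-(2,4-dihydroxyphenyl)-3,5,7-trihydroxy-6-(3-methylbut-2-en-1-yl)-4H-chromen-4-one (6-prenylmorin, achiral) | CC(C)=CCc1c(O)cc2oc(-c3ccc(O)cc3O)c(O)c(=O)c2c1O | target

**Step count and risks**

Total step count: 5. Longest linear sequence: 5 steps (1 → 3 → 5 → 7 → 9 → 10).

The three steps most likely to fail, in route order:

Step 1 (stopping cleanly at the tetra-ether, with tri- and penta-ethers as contaminants). The fallback sets out from 1 and comes back at 3. Instead of relying on kinetic discrimination, all five hydroxyls are capped with excess MOMCl 2 and NaH in DMF at 0 °C to room temperature. This gives 3,5,7-tris(methoxymethoxy)-2-[2,4-bis(methoxymethoxy)phenyl]-4H-chromen-4-one F1. The one acetal that sits peri to the C4 carbonyl is then removed selectively by carbonyl-assisted methanolysis with a trace of HCl in MeOH–CH2Cl2 at 0 °C; the product is stabilized by the re-formed hydrogen bond. This frees only the 5-OH and delivers 3.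

Step 3 (the Claisen shift may be sluggish for an unsubstituted allyl ether, or the MOM acetals may suffer at 130 °C). The fallback sets out from 3 and comes back at 9, bypassing 5, 7 and the metathesis. Compound 3 is O-alkylated with prenyl bromide (1-bromo-3-methylbut-2-ene, CC(C)=CCBr) and K2CO3 in DMF at 60 °C. This gives 3,7-bis(methoxymethoxy)-2-[2,4-bis(methoxymethoxy)phenyl]-5-[(3-methylbut-2-en-1-yl)oxy]-4H-chromen-4-one F2. F2 is then stirred with Florisil (activated magnesium silicate, MgSiO3) in CH2Cl2–toluene at room temperature. This is a surface-acid-promoted formal [1,3] O→C prenyl shift through a tight phenoxide/prenyl-cation pair, which collapses mainly at the adjacent C6 and gives 9 directly. Any 8-prenyl isomer is removed by chromatography, and the reaction is stopped before chroman formation sets in.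

Step 5 (acid may add the 5-OH or 7-OH across the prenyl olefin). The fallback sets out from 7 and comes back at 10. The order of the last two operations is inverted so that the acid-sensitive prenyl olefin never meets acid. Compound 7 is deprotected with methanolic HCl, which does not protonate the monosubstituted allyl olefin. This gives 2-(2,4-dihydroxyphenyl)-3,5,7-trihydroxy-6-(prop-2-en-1-yl)-4H-chromen-4-one F3. F3 is then subjected to cross-metathesis with 8 (second-generation Grubbs catalyst RuCl2(=CHPh)(PCy3)(H2IMes), THF–CH2Cl2, 40 °C) to give 10; the risk moved into this step is that the free flavonol chelates ruthenium.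

**Further compounds**

F1 | step 1 | 3,5,7-tris(methoxymethoxy)-2-[2,4-bis(methoxymethoxy)phenyl]-4H-chromen-4-one | COCOc1cc(OCOC)c2c(=O)c(OCOC)c(-c3ccc(OCOC)cc3OCOC)oc2c1
F2 | step 3 | 3,7-bis(methoxymethoxy)-2-[2,4-bis(methoxymethoxy)phenyl]-5-[(3-methylbut-2-en-1-yl)oxy]-4H-chromen-4-one | CC(C)=CCOc1cc(OCOC)cc2oc(-c3ccc(OCOC)cc3OCOC)c(OCOC)c(=O)c12
F3 | step 5 | 2-(2,4-dihydroxyphenyl)-3,5,7-trihydroxy-6-(prop-2-en-1-yl)-4H-chromen-4-one | C=CCc1c(O)cc2oc(-c3ccc(O)cc3O)c(O)c(=O)c2c1O
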